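## Retrosynthetic overview
1. The target comes from fluoride desilylation and enantioselective CBS 1,2-reduction, in one flask, of the 6-(3-methyl-2-oxobut-3-enyl) ketone. The only stereocentre is set last, after all C–C bonds are in place.
2. The key disconnection is C6–CH2. The C6–H of a chelated 5-hydroxy-7-silyloxyisoflavone (innately nucleophilic) is joined to the enolonium ion (+)CH2–C(=O)–C(CH3)=CH2, a ketone α-carbon (also innately nucleophilic) whose polarity is reversed with trivalent iodine.
3. The enolonium precursor is a TMS dienol ether made from 3-methylbut-3-en-2-one. The arene partner is the 7,4'-bis-TBS ether of genistein.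
4. No ring is built. Rings A, C and B arrive intact in genistein, and only the C5 side chain is added.

Assumption: the [C@H] centre of the given SMILES is (R) (O > isopropenyl > CH2Ar > H), and genistein, a bulk soy isoflavone, counts as a commercial starting material.

## Route

Step 1
Reactants: 1 genistein (5,7-dihydroxy-3-(4-hydroxyphenyl)-4H-chromen-4-one)
Product: 2 7,4'-bis-O-TBS-genistein (5-OH free)
Conditions: TBSCl (2.2 equiv), imidazole (4.4 equiv), DMF, 0 °C → rt
Reagents that add atoms: tert-butyldimethylsilyl chloride, CC(C)(C)[Si](C)(C)Cl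
Why: Chemoselective silyl ether formation, in which the acidic 7-OH and 4'-OH react while the 5-OH stays free because it is locked in a hydrogen bond to the C4 carbonyl, and this free chelated OH later steers substitution to C6; no stereocentre is involved.

Step 2
Reactants: 3 3-methylbut-3-en-2-one (methyl isopropenyl ketone)
Product: 4 trimethyl[(3-methylbuta-1,3-dien-2-yl)oxy]silane
Conditions: TMSOTf (1.1 equiv), Et3N (1.3 equiv), Et2O, 0 °C; pentane extraction, distillation
Reagents that add atoms: trimethylsilyl triflate, C[Si](C)(C)OS(=O)(=O)C(F)(F)F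
Why: Soft enolisation with silyl triflate and amine, in which the acetyl CH3 is the only enolisable position of 3, so a single cross-conjugated 2-silyloxydiene forms; no stereocentre is involved.

Step 3 (key step)
Reactants: 4 trimethyl[(3-methylbuta-1,3-dien-2-yl)oxy]silane; 2 7,4'-bis-O-TBS-genistein
Product: 6 6-(3-methyl-2-oxobut-3-en-1-yl)-7,4'-bis-O-TBS-genistein, via enolonium tosylate 5 (not isolated)
Conditions: PhI(OH)OTs (1.5 equiv), BF3·OEt2 (1.5 equiv), CH2Cl2, −78 °C, then 4 (1.5 equiv), 10 min; then 2 (1.0 equiv), −78 → −30 °C; cold aq NaHCO3 quench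
Reagents that add atoms: hydroxy(tosyloxy)iodobenzene (Koser's reagent), Cc1ccc(cc1)S(=O)(=O)OI(O)c1ccccc1 (its PhI–OTs unit is present only in 5; none of its atoms end up in 6)
Why: Proposed new method: PhI(OH)OTs/BF3 turns the silyl enol ether at −78 °C into the O-bound trivalent-iodine enolate 5, whose terminal CH2 is now electrophilic (SN2'-type attack expels PhI and tosylate), and because all oxidant is consumed before the phenol is added, ring A of 2 can attack it in a Friedel–Crafts sense, expected at C6 because the 5-OH···O=C4 chelate localises the C6=C7 enol-ether bond (the same C6 preference is known for Mannich aminomethylation and dichloroiodate iodination of 5-hydroxy-7-alkoxyisoflavones), the closest known reaction type being the two-stage metal-free α-arylation of ketone-derived enolonium species with electron-rich arenes and heteroarenes; no stereocentre is formed.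

Step 4
Reactants: 6 6-(3-methyl-2-oxobut-3-en-1-yl)-7,4'-bis-O-TBS-genistein
Product: 9 (R)-6-(2-hydroxy-3-methylbut-3-en-1-yl)genistein (target), via catechol borate ester 7 (not isolated), via bis-TBS (R)-carbinol 8 (not isolated)
Conditions: (S)-Me-CBS [(S)-tetrahydro-1-methyl-3,3-diphenyl-1H,3H-pyrrolo[1,2-c][1,3,2]oxazaborole, 20 mol %], catecholborane (2.5 equiv), toluene, −78 °C; then MeOH, KHF2 (6 equiv), −78 °C → rt; aqueous work-up
Reagents that add atoms: catecholborane, B1Oc2ccccc2O1 (its boron–catechol unit is present only in 7; only its hydride ends up in 9)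
Why: Corey–Bakshi–Shibata reduction followed by fluoride desilylation in the same flask, in which the ketone binds the (S)-oxazaborolidine–catecholborane complex anti to the α-branched sp2 isopropenyl group (large) and syn to CH2Ar (small), so hydride adds to the face giving the (R)-carbinol just as acetophenone gives (R)-1-phenylethanol, while 1,2-reduction at −78 °C outruns conjugate reduction, the vinylogous-ester C4 carbonyl is inert, and KHF2/MeOH then cleaves the borate and the two phenolic silyl ethers without touching the allylic stereocentre.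

## Compound list
1 | genistein | Oc1cc(O)c2c(=O)c(-c3ccc(O)cc3)coc2c1 | starting material
2 | 7,4'-bis-O-TBS-genistein (5-OH free) | CC(C)(C)[Si](C)(C)Oc1cc(O)c2c(=O)c(-c3ccc(O[Si](C)(C)C(C)(C)C)cc3)coc2c1 | intermediate
3 | 3-methylbut-3-en-2-one | CC(=O)C(C)=C | starting material
4 | trimethyl[(3-methylbuta-1,3-dien-2-yl)oxy]silane | C=C(C)C(=C)O[Si](C)(C)C | intermediate
5 | [(3-methylbuta-1,3-dien-2-yl)oxy](phenyl)-λ3-iodanyl tosylate (O-bound enolonium species, BF3-activated) | C=C(C)C(=C)OI(c1ccccc1)OS(=O)(=O)c1ccc(C)cc1 | intermediate (not isolated)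
6 | 7-(TBSO)-3-[4-(TBSO)phenyl]-5-hydroxy-6-(3-methyl-2-oxobut-3-en-1-yl)-4H-chromen-4-one | C=C(C)C(=O)Cc1c(O[Si](C)(C)C(C)(C)C)cc2occ(-c3ccc(O[Si](C)(C)C(C)(C)C)cc3)c(=O)c2c1O | intermediate
7 | (R)-side-chain O-(1,3,2-benzodioxaborol-2-yl) ether of 8 | C=C(C)[C@H](OB1Oc2ccccc2O1)Cc1c(O[Si](C)(C)C(C)(C)C)cc2occ(-c3ccc(O[Si](C)(C)C(C)(C)C)cc3)c(=O)c2c1O | intermediate (not isolated)
8 | 7-(TBSO)-3-[4-(TBSO)phenyl]-5-hydroxy-6-[(2R)-2-hydroxy-3-methylbut-3-en-1-yl]-4H-chromen-4-one | C=C(C)[C@H](O)Cc1c(O[Si](C)(C)C(C)(C)C)cc2occ(-c3ccc(O[Si](C)(C)C(C)(C)C)cc3)c(=O)c2c1O | intermediate (not isolated)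
9 | 5,7-dihydroxy-6-[(2R)-2-hydroxy-3-methylbut-3-en-1-yl]-3-(4-hydroxyphenyl)-4H-chromen-4-one | C=C(C)[C@H](O)Cc1c(O)cc2occ(-c3ccc(O)cc3)c(=O)c2c1O | target

## Step count and risks
Total step count: 4. Longest linear sequence: 3 (1 → 2 → 6 → 9).

**Most likely to fail: step 3.**
- Possible failures are attack at C8 or at both positions, and capture of 5 by the pyrone carbonyl oxygen or the 5-OH.
- BF3 binding to the pyrone could deactivate ring A.
- Acid could cyclodehydrate 6 to a 2-isopropenylfuran if the quench is not cold.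
- The C6 assignment is checked by HMBC from the chelated 5-OH proton.
- Fallback: set out from 2 and iodinate ortho to the chelated OH with benzyltrimethylammonium dichloroiodate (BnNMe3 ICl2) and CaCO3 in CH2Cl2–MeOH. This gives 6-iodo-7,4'-bis-O-TBS-genistein F1. Then treat 4 (2.5 equiv) with Bu3SnF in toluene at 90 °C to form the tributyltin enolate of 3-methylbut-3-en-2-one F2 in situ. Couple F2 with F1 under PdCl2(P(o-tol)3)2 (5 mol %). The C–I bond, not the innate ring selectivity, now fixes the regiochemistry. The sequence comes back to the route at 6.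

**Second: step 4.**
- The bulky CH2Ar group may erode the large/small discrimination of the CBS catalyst, and catecholborane can reduce s-cis enones in the 1,4 sense.
- Fallback: set out from 6 and reduce it without stereocontrol under Luche conditions (NaBH4, CeCl3·7H2O, MeOH–THF, −78 °C) to the racemic bis-TBS carbinol F3. Resolve F3 kinetically with Burkholderia cepacia lipase and vinyl acetate in MTBE at 30 °C, to slightly above half conversion. By the Kazlauskas rule (CH2Ar large, isopropenyl medium) the (S)-enantiomer is acylated to the (S)-acetate F4. The unreacted alcohol is the (R)-carbinol, so the sequence comes back to the route at 8. Compound 8 is then carried through the KHF2/MeOH stage.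

**Third: step 2.**
- The diene 4 is volatile and hydrolytically labile, and both 3 and 4 polymerise or dimerise easily.
- Fallback: set out from 2 and replace 3 and 4 by a masked enone. Commercial 3-hydroxy-3-methylbutan-2-one is bis-silylated (TMSOTf 2.2 equiv, Et3N, CH2Cl2, 0 °C) to 3-methyl-2,3-bis(trimethylsilyloxy)but-1-ene F5. This is converted with PhI(OH)OTs/BF3·OEt2 at −78 °C into the saturated enolonium tosylate F6, which 2 traps as in step 3. The tertiary TMS ether is lost on work-up, giving 6-(3-hydroxy-3-methyl-2-oxobutyl)-7,4'-bis-O-TBS-genistein F7. Syn-elimination with the Burgess reagent (methyl N-(triethylammoniosulfonyl)carbamate, THF, 50 °C) installs the isopropenyl group, and the sequence comes back to the route at 6.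

## Further compounds
F1 | step 3 | 6-iodo-7,4'-bis-O-TBS-genistein | CC(C)(C)[Si](C)(C)Oc1cc2occ(-c3ccc(O[Si](C)(C)C(C)(C)C)cc3)c(=O)c2c(O)c1I
F2 | step 3 | tributyltin enolate of 3-methylbut-3-en-2-one | C=C(C)C(=C)O[Sn](CCCC)(CCCC)CCCC
F3 | step 4 | racemic bis-TBS carbinol (racemate of 8) | C=C(C)C(O)Cc1c(O[Si](C)(C)C(C)(C)C)cc2occ(-c3ccc(O[Si](C)(C)C(C)(C)C)cc3)c(=O)c2c1O
F4 | step 4 | (S)-acetate of the bis-TBS carbinol | C=C(C)[C@@H](OC(C)=O)Cc1c(O[Si](C)(C)C(C)(C)C)cc2occ(-c3ccc(O[Si](C)(C)C(C)(C)C)cc3)c(=O)c2c1O
F5 | step 2 | 3-methyl-2,3-bis(trimethylsilyloxy)but-1-ene | C=C(O[Si](C)(C)C)C(C)(C)O[Si](C)(C)C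
F6 | step 2 | {[3-methyl-3-(trimethylsilyloxy)but-1-en-2-yl]oxy}(phenyl)-λ3-iodanyl tosylate | C=C(OI(c1ccccc1)OS(=O)(=O)c1ccc(C)cc1)C(C)(C)O[Si](C)(C)C
F7 | step 2 | 6-(3-hydroxy-3-methyl-2-oxobutyl)-7,4'-bis-O-TBS-genistein | CC(C)(O)C(=O)Cc1c(O[Si](C)(C)C(C)(C)C)cc2occ(-c3ccc(O[Si](C)(C)C(C)(C)C)cc3)c(=O)c2c1O
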